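**Retrosynthetic overview**
- The hydroperoxide comes from the tertiary allylic alcohol (perhydrolysis), which comes from a terminal alkene by cross-metathesis; the acetate comes from a ketone on the eight-membered ring.
- The side chain is attached by an iminium-catalysed Michael addition of the tricyclic keto-butenolide to (E)-crotonaldehyde.
- The keto-butenolide comes from a cyclooctadiene-fused butenolide (epoxidation, isomerisation); the butenolide is closed by carbonylative lactonisation of a vinyl triflate.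
- Key step: two-carbon ring expansion. Methyl propiolate is inserted into the C(O)–CH2 bond of a cyclopropyl ketone via a silyloxycyclobutene, retro-aldol fragmentation and enolate triflation.
- Ring order: cyclohexenone (from propanal and methyl vinyl ketone), then cyclopropane, then transient cyclobutene, then eight-membered ring, then butenolide.

Assumption: the target is the enantiomer written in the SMILES; in the text C1 = CHOAc, C2 = ring CH2, C3 = CHMe, C4/C5 = cyclopropane CH (C5 next to the lactone), C6/C7 = lactone α/β carbons, C8 = CH bearing the side chain, C9 = cyclopropane CH2, C10 = lactone C=O, C11 = lactone CH2, C1′–C5′ = side chain.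

**Step 1**
Reactants: 1 propanal; 2 but-3-en-2-one
Product: 4 (4R)-4-methylcyclohex-2-en-1-one, via keto aldehyde 3 (not isolated)
Conditions: (S)-α,α-diphenylprolinol methyl ether (5 mol %), ethyl 3,4-dihydroxybenzoate (20 mol %), neat, 4 °C; then LiOH (10 mol %), iPrOH, 25 °C
Reagents that add atoms: none
Why: Enamine-catalysed Michael addition (the (S)-catalyst shields one enamine face and sets the methyl-bearing centre as R) followed by intramolecular aldol condensation, i.e. an organocatalytic Robinson annulation.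

**Step 2**
Reactants: 4 (4R)-4-methylcyclohex-2-en-1-one
Product: 5 (1S,5R,6S)-5-methylbicyclo[4.1.0]heptan-2-one
Conditions: Me3S(O)I, NaH, DMSO, 25 → 50 °C
Reagents that add atoms: trimethylsulfoxonium iodide, C[S+](C)(C)=O.[I-]
Why: Corey–Chaykovsky cyclopropanation (conjugate addition of the sulfoxonium ylide, then 3-exo-tet closure); the ylide adds anti to the adjacent C3 methyl, giving the trans cyclopropane (C4 S, C5 S), with the minor cis isomer removed by chromatography.

**Step 3**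
Reactants: 5 (1S,5R,6S)-5-methylbicyclo[4.1.0]heptan-2-one
Product: 6 tert-butyl(dimethyl){[(1S,5R,6S)-5-methylbicyclo[4.1.0]hept-2-en-2-yl]oxy}silane
Conditions: TBSOTf, Et3N, CH2Cl2, 0 °C
Reagents that add atoms: tert-butyldimethylsilyl triflate, CC(C)(C)[Si](C)(C)OS(=O)(=O)C(F)(F)F
Why: Soft enolisation and O-silylation; the ketone can enolise only towards the CH2 (C1) because the other α-carbon is the cyclopropane bridgehead, so one silyl enol ether forms and no stereocentre is touched.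

**Step 4**
Reactants: 6 tert-butyl(dimethyl){[(1S,5R,6S)-5-methylbicyclo[4.1.0]hept-2-en-2-yl]oxy}silane; 7 methyl prop-2-ynoate
Product: 10 methyl (1S,2Z,4Z,7R,8S)-7-methyl-2-{[(trifluoromethyl)sulfonyl]oxy}bicyclo[6.1.0]nona-2,4-diene-3-carboxylate, via silyloxycyclobutene 8 (not isolated), via ring-expanded enolate 9 (not isolated)
Conditions: Tf2NH (2 mol %), CH2Cl2, −78 °C; then Bu4N[Ph3SiF2] (TBAT), THF, −78 → 0 °C; then PhNTf2, 0 → 25 °C
Reagents that add atoms: N-phenylbis(trifluoromethanesulfonimide), O=S(=O)(N(c1ccccc1)S(=O)(=O)C(F)(F)F)C(F)(F)F (triflyl group); tetrabutylammonium difluorotriphenylsilicate, CCCC[N+](CCCC)(CCCC)CCCC.F[Si-](F)(c1ccccc1)(c1ccccc1)c1ccccc1 (only the counter-ion of 9)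
Why: Proposed new method: one-flask formal insertion of the alkyne into the C6–C1 bond of a simple ketone — acid-catalysed Mukaiyama–Michael/aldol closure of 6 onto 7 gives cyclobutene 8 (closest known reaction: the acid-catalysed (2+2) union of silyl enol ethers with propiolates), fluoride unmasks the strained cyclobutenolate, which fragments by stepwise anionic retro-aldol cleavage of the C6–C1 bond (driven by ring strain and by formation of the vinylogous β-keto ester enolate 9; related to the enamine–propiolate two-carbon ring enlargement), and 9 is O-sulfonylated in situ; the three existing stereocentres are spectators and both new ring alkenes are Z by ring constraint.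

**Step 5**
Reactants: 10 methyl (1S,2Z,4Z,7R,8S)-7-methyl-2-{[(trifluoromethyl)sulfonyl]oxy}bicyclo[6.1.0]nona-2,4-diene-3-carboxylate
Product: 11 [(1S,2Z,4Z,7R,8S)-3-(hydroxymethyl)-7-methylbicyclo[6.1.0]nona-2,4-dien-2-yl] trifluoromethanesulfonate
Conditions: iBu2AlH (2.5 equiv), CH2Cl2, −78 °C
Reagents that add atoms: none
Why: 1,2-Reduction of the ester by the aluminium hydride at low temperature, under which vinyl triflate and diene are inert; no stereocentre is involved.

**Step 6**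
Reactants: 11 [(1S,2Z,4Z,7R,8S)-3-(hydroxymethyl)-7-methylbicyclo[6.1.0]nona-2,4-dien-2-yl] trifluoromethanesulfonate
Product: 12 (2S,4S,5R,7Z)-5-methyl-11-oxatricyclo[7.3.0.0^{2,4}]dodeca-1(9),7-dien-12-one
Conditions: CO (1 atm), Pd(PPh3)4 (5 mol %), Bu3N, LiCl, MeCN, 65 °C
Reagents that add atoms: carbon monoxide, [C-]#[O+]
Why: Carbonylative lactonisation: oxidative addition of the vinyl triflate to zerovalent palladium, CO insertion and capture of the acyl complex by the neighbouring CH2OH close the butenolide with C10 on C6; no stereocentre is affected.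

**Step 7**
Reactants: 12 (2S,4S,5R,7Z)-5-methyl-11-oxatricyclo[7.3.0.0^{2,4}]dodeca-1(9),7-dien-12-one
Product: 13 (2S,4S,5R,7R,8S)-7,8-epoxy-5-methyl-11-oxatricyclo[7.3.0.0^{2,4}]dodec-1(9)-en-12-one
Conditions: DMDO, acetone, 0 °C
Reagents that add atoms: dimethyldioxirane, CC1(C)OO1
Why: Electrophilic epoxidation of the more electron-rich γ,δ-alkene of the dienolide; the epoxide is drawn on the α-face (taken as the exposed face of the folded ring), and the other face would give the same ketone in step 8.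

**Step 8**
Reactants: 13 (2S,4S,5R,7R,8S)-7,8-epoxy-5-methyl-11-oxatricyclo[7.3.0.0^{2,4}]dodec-1(9)-en-12-one
Product: 14 (2S,4S,5R)-5-methyl-11-oxatricyclo[7.3.0.0^{2,4}]dodec-1(9)-ene-7,12-dione
Conditions: Pd(PPh3)4 (5 mol %), THF, 25 °C; then Et3N (cat.)
Reagents that add atoms: none
Why: Vinyl epoxide isomerisation: zerovalent palladium opens the allylic C8–O bond to a π-allyl alkoxide, β-hydride elimination of C1–H and hydride return to the allyl terminus give the β,γ-unsaturated ketone (amine equilibration secures the conjugated butenolide tautomer); both epoxide stereocentres are erased.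

**Step 9**
Reactants: 14 (2S,4S,5R)-5-methyl-11-oxatricyclo[7.3.0.0^{2,4}]dodec-1(9)-ene-7,12-dione; 15 (2E)-but-2-enal
Product: 16 (3R)-3-[(2S,4S,5R,8S)-5-methyl-7,12-dioxo-11-oxatricyclo[7.3.0.0^{2,4}]dodec-1(9)-en-8-yl]butanal
Conditions: (S)-α,α-diphenylprolinol trimethylsilyl ether (20 mol %), LiOAc (20 mol %), CH2Cl2–MeOH, 0 °C
Reagents that add atoms: none
Why: Iminium-catalysed Michael addition of the doubly activated C8–H2 (α to the ketone, vinylogous to the lactone); the (S)-catalyst shields one face of the iminium β-carbon and sets C1′ as R, while C8 is set by attack on the exposed α-face of the ring dienolate (the C2–C4 bridge covers the β-face) and, being still acidic, can be equilibrated to the 8S epimer.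

**Step 10**
Reactants: 16 (3R)-3-[(2S,4S,5R,8S)-5-methyl-7,12-dioxo-11-oxatricyclo[7.3.0.0^{2,4}]dodec-1(9)-en-8-yl]butanal
Product: 17 (2S,4S,5R,8S)-5-methyl-8-[(2R)-pent-4-en-2-yl]-11-oxatricyclo[7.3.0.0^{2,4}]dodec-1(9)-ene-7,12-dione
Conditions: CH2I2, Zn, Ti(OiPr)4, THF, 0 → 25 °C
Reagents that add atoms: diiodomethane, ICI
Why: Aldehyde-selective Takai-type methylenation with the non-basic CH2I2/Zn/Ti(OiPr)4 reagent, which leaves the ketone, the lactone and the epimerisable C8 centre untouched.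

**Step 11**
Reactants: 17 (2S,4S,5R,8S)-5-methyl-8-[(2R)-pent-4-en-2-yl]-11-oxatricyclo[7.3.0.0^{2,4}]dodec-1(9)-ene-7,12-dione
Product: 19 (2S,4S,5R,7R,8S)-5-methyl-12-oxo-8-[(2R)-pent-4-en-2-yl]-11-oxatricyclo[7.3.0.0^{2,4}]dodec-1(9)-en-7-yl acetate, via alkoxyaluminate 18 (not isolated)
Conditions: LiAlH(OtBu)3, THF, −40 → 0 °C; then Ac2O, DMAP, 0 → 25 °C
Reagents that add atoms: acetic anhydride, CC(=O)OC(C)=O (acetyl group); LiAlH(OtBu)3, [Li+].CC(C)(C)O[AlH-](OC(C)(C)C)OC(C)(C)C (only the aluminate part of 18)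
Why: Diastereoselective hydride reduction of the C1 ketone (hydride enters anti to the adjacent C8 side chain, as for 2-alkylcyclooctanones, giving the cis 7R alcohol) followed by in situ acetylation of the alkoxide; this mild hydride does not reduce the fully substituted butenolide.

**Step 12**
Reactants: 19 (2S,4S,5R,7R,8S)-5-methyl-12-oxo-8-[(2R)-pent-4-en-2-yl]-11-oxatricyclo[7.3.0.0^{2,4}]dodec-1(9)-en-7-yl acetate; 20 2-methylbut-3-en-2-ol
Product: 21 (2S,4S,5R,7R,8S)-8-[(2R,4E)-6-hydroxy-6-methylhept-4-en-2-yl]-5-methyl-12-oxo-11-oxatricyclo[7.3.0.0^{2,4}]dodec-1(9)-en-7-yl acetate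
Conditions: 20 (5 equiv), second-generation Hoveyda–Grubbs catalyst (5 mol %), CH2Cl2, 40 °C
Reagents that add atoms: none
Why: Olefin cross-metathesis of the terminal alkene with an excess of the hindered tertiary allylic alcohol, which does not homodimerise, gives the E-disubstituted alkene under thermodynamic control.

**Step 13**
Reactants: 21 (2S,4S,5R,7R,8S)-8-[(2R,4E)-6-hydroxy-6-methylhept-4-en-2-yl]-5-methyl-12-oxo-11-oxatricyclo[7.3.0.0^{2,4}]dodec-1(9)-en-7-yl acetate
Product: 22 (2S,4S,5R,7R,8S)-8-[(2R,4E)-6-hydroperoxy-6-methylhept-4-en-2-yl]-5-methyl-12-oxo-11-oxatricyclo[7.3.0.0^{2,4}]dodec-1(9)-en-7-yl acetate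
Conditions: 50% aq. H2O2, H2SO4 (cat.), Et2O, 0 °C
Reagents that add atoms: hydrogen peroxide, OO
Why: Acid-catalysed perhydrolysis (SN1 substitution through the tertiary allylic cation, captured by H2O2 at the tertiary terminus) gives the tertiary hydroperoxide with the E-alkene retained; no ring stereocentre is involved.

**Compound list**
1 | propanal | CCC=O | starting material
2 | but-3-en-2-one | CC(=O)C=C | starting material
3 | (2R)-2-methyl-5-oxohexanal | CC(=O)CC[C@@H](C)C=O | intermediate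
4 | (4R)-4-methylcyclohex-2-en-1-one | C1C[C@@H](C)C=CC1=O | intermediate
5 | (1S,5R,6S)-5-methylbicyclo[4.1.0]heptan-2-one | C1C[C@@H](C)[C@@H]2C[C@@H]2C1=O | intermediate
6 | tert-butyl(dimethyl){[(1S,5R,6S)-5-methylbicyclo[4.1.0]hept-2-en-2-yl]oxy}silane | C1C[C@@H](C)[C@@H]2C[C@@H]2C=1O[Si](C)(C)C(C)(C)C | intermediate
7 | methyl prop-2-ynoate | C#CC(=O)OC | starting material
8 | methyl (2S,4S,5R)-1-[(tert-butyldimethylsilyl)oxy]-5-methyltricyclo[5.2.0.0^{2,4}]non-8-ene-9-carboxylate (1,7-cis fusion, cyclobutene anti to the cyclopropane CH2) | [C@H]12C[C@@H](C)[C@@H]3C[C@@H]3[C@@]1(O[Si](C)(C)C(C)(C)C)C(C(=O)OC)=C2 | intermediate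
9 | tetrabutylammonium (1S,2Z,4Z,7R,8S)-3-(methoxycarbonyl)-7-methylbicyclo[6.1.0]nona-2,4-dien-2-olate | CCCC[N+](CCCC)(CCCC)CCCC.C1[C@@H](C)[C@@H]2C[C@@H]2/C([O-])=C(C(=O)OC)\C=C/1 | intermediate
10 | methyl (1S,2Z,4Z,7R,8S)-7-methyl-2-{[(trifluoromethyl)sulfonyl]oxy}bicyclo[6.1.0]nona-2,4-diene-3-carboxylate | C1[C@@H](C)[C@@H]2C[C@@H]2/C(OS(=O)(=O)C(F)(F)F)=C(C(=O)OC)\C=C/1 | intermediate
11 | [(1S,2Z,4Z,7R,8S)-3-(hydroxymethyl)-7-methylbicyclo[6.1.0]nona-2,4-dien-2-yl] trifluoromethanesulfonate | C1[C@@H](C)[C@@H]2C[C@@H]2/C(OS(=O)(=O)C(F)(F)F)=C(CO)\C=C/1 | intermediate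
12 | (2S,4S,5R,7Z)-5-methyl-11-oxatricyclo[7.3.0.0^{2,4}]dodeca-1(9),7-dien-12-one | C1[C@@H](C)[C@@H]2C[C@@H]2C2=C(COC2=O)/C=C\1 | intermediate
13 | (2S,4S,5R,7R,8S)-7,8-epoxy-5-methyl-11-oxatricyclo[7.3.0.0^{2,4}]dodec-1(9)-en-12-one | O1[C@@H]2C[C@@H](C)[C@@H]3C[C@@H]3C3=C(COC3=O)[C@H]12 | intermediate
14 | (2S,4S,5R)-5-methyl-11-oxatricyclo[7.3.0.0^{2,4}]dodec-1(9)-ene-7,12-dione | O=C1C[C@@H](C)[C@@H]2C[C@@H]2C2=C(COC2=O)C1 | intermediate
15 | (2E)-but-2-enal | C/C=C/C=O | starting material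
16 | (3R)-3-[(2S,4S,5R,8S)-5-methyl-7,12-dioxo-11-oxatricyclo[7.3.0.0^{2,4}]dodec-1(9)-en-8-yl]butanal | O=C1C[C@@H](C)[C@@H]2C[C@@H]2C2=C(COC2=O)[C@@H]1[C@H](C)CC=O | intermediate
17 | (2S,4S,5R,8S)-5-methyl-8-[(2R)-pent-4-en-2-yl]-11-oxatricyclo[7.3.0.0^{2,4}]dodec-1(9)-ene-7,12-dione | O=C1C[C@@H](C)[C@@H]2C[C@@H]2C2=C(COC2=O)[C@@H]1[C@H](C)CC=C | intermediate
18 | lithium tri-tert-butoxy{[(2S,4S,5R,7R,8S)-5-methyl-12-oxo-8-[(2R)-pent-4-en-2-yl]-11-oxatricyclo[7.3.0.0^{2,4}]dodec-1(9)-en-7-yl]oxy}aluminate | [Li+].CC(C)(C)O[Al-](OC(C)(C)C)(OC(C)(C)C)O[C@@H]1C[C@@H](C)[C@@H]2C[C@@H]2C2=C(COC2=O)[C@@H]1[C@H](C)CC=C | intermediate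
19 | (2S,4S,5R,7R,8S)-5-methyl-12-oxo-8-[(2R)-pent-4-en-2-yl]-11-oxatricyclo[7.3.0.0^{2,4}]dodec-1(9)-en-7-yl acetate | CC(=O)O[C@@H]1C[C@@H](C)[C@@H]2C[C@@H]2C2=C(COC2=O)[C@@H]1[C@H](C)CC=C | intermediate
20 | 2-methylbut-3-en-2-ol | CC(C)(O)C=C | starting material
21 | (2S,4S,5R,7R,8S)-8-[(2R,4E)-6-hydroxy-6-methylhept-4-en-2-yl]-5-methyl-12-oxo-11-oxatricyclo[7.3.0.0^{2,4}]dodec-1(9)-en-7-yl acetate | CC(=O)O[C@@H]1C[C@@H](C)[C@@H]2C[C@@H]2C2=C(COC2=O)[C@@H]1[C@H](C)C/C=C/C(C)(C)O | intermediate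
22 | (2S,4S,5R,7R,8S)-8-[(2R,4E)-6-hydroperoxy-6-methylhept-4-en-2-yl]-5-methyl-12-oxo-11-oxatricyclo[7.3.0.0^{2,4}]dodec-1(9)-en-7-yl acetate | CC(=O)O[C@@H]1C[C@@H](C)[C@@H]2C[C@@H]2C2=C(COC2=O)[C@@H]1[C@H](C)C/C=C/C(C)(C)OO | target

**Step count and risks**
Total step count: 13. Longest linear sequence: 13 steps (1/2 → 22).

The three steps most likely to fail:

- **Step 4 (the proposed new ring expansion).** The cyclobutene may not form cleanly on the cyclopropyl ketone enol ether, or fluoride-triggered fragmentation and triflation may not telescope. The fallback uses known chemistry and sets out from ketone 5. Condensation with pyrrolidine (TsOH cat., benzene, water removal) gives the enamine 1-[(1S,5R,6S)-5-methylbicyclo[4.1.0]hept-2-en-2-yl]pyrrolidine F1. F1 and methyl propiolate 7 (Et2O, then warm toluene) give the aminocyclobutene methyl (2S,4S,5R)-5-methyl-1-(pyrrolidin-1-yl)tricyclo[5.2.0.0^{2,4}]non-8-ene-9-carboxylate F2, which opens in the same flask to the ring-enlarged dienamine methyl (1S,2Z,4Z,7R,8S)-7-methyl-2-(pyrrolidin-1-yl)bicyclo[6.1.0]nona-2,4-diene-3-carboxylate F3 (the classical enamine–acetylenic ester two-carbon ring enlargement). Aqueous AcOH hydrolyses F3 to the β-keto ester methyl (1S,4Z,7R,8S)-7-methyl-2-oxobicyclo[6.1.0]non-4-ene-3-carboxylate F4, and NaH/PhNTf2 in THF converts F4 into triflate 10, where the route is rejoined.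

- **Step 9 (Michael addition).** The risks are C6 versus C8 attack of the extended enolate, low reactivity of this new pronucleophile, and the C8 configuration, which rests on substrate control. The fallback sets out from 14. TBSOTf/Et3N gives the silyl dienol ether (2S,4S,5R)-7-[(tert-butyldimethylsilyl)oxy]-5-methyl-11-oxatricyclo[7.3.0.0^{2,4}]dodeca-1(9),7-dien-12-one F5. A Mukaiyama–Michael addition of F5 to 15 follows, catalysed by the trifluoroacetate salt of 5-benzyl-2-tert-butyl-3-methylimidazolidin-4-one (the enantiomer that exposes the same enal face as the (S)-prolinol catalyst) in CH2Cl2/H2O at −40 °C. The pre-formed nucleophile reacts only at C8, and hydrolytic work-up returns to 16.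

- **Step 13 (perhydrolysis).** The allylic cation may be captured at the secondary terminus or lose a proton to a diene, and the acetate is exposed to acid. The fallback sets out from 19 and 20 and moves the substitution onto the simple alcohol. 20 with 50% H2O2/H2SO4 gives 3-hydroperoxy-3-methylbut-1-ene F6. 2-Methoxypropene/PPTS protects it as 3-[(2-methoxypropan-2-yl)peroxy]-3-methylbut-1-ene F7. Cross-metathesis of 19 with F7 (second-generation Hoveyda–Grubbs catalyst, CH2Cl2, 40 °C) gives the peroxyketal (2S,4S,5R,7R,8S)-8-{(2R,4E)-6-[(2-methoxypropan-2-yl)peroxy]-6-methylhept-4-en-2-yl}-5-methyl-12-oxo-11-oxatricyclo[7.3.0.0^{2,4}]dodec-1(9)-en-7-yl acetate F8. AcOH/THF/H2O at 25 °C then releases 22.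

**Further compounds**
F1 | step 4 | 1-[(1S,5R,6S)-5-methylbicyclo[4.1.0]hept-2-en-2-yl]pyrrolidine | C1C[C@@H](C)[C@@H]2C[C@@H]2C=1N1CCCC1
F2 | step 4 | methyl (2S,4S,5R)-5-methyl-1-(pyrrolidin-1-yl)tricyclo[5.2.0.0^{2,4}]non-8-ene-9-carboxylate (1,7-cis fusion) | [C@H]12C[C@@H](C)[C@@H]3C[C@@H]3[C@@]1(N1CCCC1)C(C(=O)OC)=C2
F3 | step 4 | methyl (1S,2Z,4Z,7R,8S)-7-methyl-2-(pyrrolidin-1-yl)bicyclo[6.1.0]nona-2,4-diene-3-carboxylate | C1[C@@H](C)[C@@H]2C[C@@H]2/C(N2CCCC2)=C(C(=O)OC)\C=C/1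
F4 | step 4 | methyl (1S,4Z,7R,8S)-7-methyl-2-oxobicyclo[6.1.0]non-4-ene-3-carboxylate (C3 enolisable, not defined) | C1[C@@H](C)[C@@H]2C[C@@H]2C(=O)C(C(=O)OC)\C=C/1
F5 | step 9 | (2S,4S,5R)-7-[(tert-butyldimethylsilyl)oxy]-5-methyl-11-oxatricyclo[7.3.0.0^{2,4}]dodeca-1(9),7-dien-12-one | C1(O[Si](C)(C)C(C)(C)C)C[C@@H](C)[C@@H]2C[C@@H]2C2=C(COC2=O)C=1
F6 | step 13 | 3-hydroperoxy-3-methylbut-1-ene | CC(C)(OO)C=C
F7 | step 13 | 3-[(2-methoxypropan-2-yl)peroxy]-3-methylbut-1-ene | CC(C)(OOC(C)(C)OC)C=C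
F8 | step 13 | (2S,4S,5R,7R,8S)-8-{(2R,4E)-6-[(2-methoxypropan-2-yl)peroxy]-6-methylhept-4-en-2-yl}-5-methyl-12-oxo-11-oxatricyclo[7.3.0.0^{2,4}]dodec-1(9)-en-7-yl acetate | CC(=O)O[C@@H]1C[C@@H](C)[C@@H]2C[C@@H]2C2=C(COC2=O)[C@@H]1[C@H](C)C/C=C/C(C)(C)OOC(C)(C)OC
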